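**Plan**
1. Retrosynthesis: the benzoyl groups on O5 and O2 are cut first, the C2 carbinol is taken back to a ketone, the C3=C4 alkene plus the C1 hydroxyl to a C1–O–C4 ether bridge, the C5/C6 diol to an alkene, and finally the ring bonds C1–C2 and C3–C4 to a furan and a two-carbon dienophile.
2. Enabling feature: the C1 oxygen is 1,4 to alkene carbon C4 and cis to the C5 and C6 oxygens, the pattern of an exo-dihydroxylated 7-oxabicyclo[2.2.1]heptane whose bridgehead C1 carries the C7 benzoyloxymethyl group of a furfuryl ester.
3. Forward: furfuryl benzoate and 2-bromoacrolein give the six-membered carbocycle with its temporary oxygen bridge in one cycloaddition; osmylation, acetonide protection and unmasking of the bromo aldehyde (Pinnick, Curtius, hydrolysis) lead to the C2 ketone.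
4. Silyl-triflate-induced β-elimination then opens the bridge (the only ring change after the cycloaddition); directed reduction at C2, benzoylation of O2, acetonide removal and benzoylation of O5 finish the route.
5. Stereochemistry: C1 and the bridgehead C4 come from the catalyst-controlled Diels–Alder reaction; C5 and C6 from exo-face osmylation (cis to the C1 oxygen); C2 from hydride delivered by the C1 hydroxyl (trans to it).

Key step: step 3

Numbering: target locants C1–C7 are used for every compound (C1 quaternary carbinol, C2 and C5 benzoate carbons, C3=C4, C6 free carbinol, C7 the exocyclic CH2). In the bicyclic compounds they coincide with the 7-oxabicyclo[2.2.1]heptane locants, the bridge oxygen joining C1 and C4.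

Assumption: the L-tryptophan-derived B-butyl oxazaborolidinone is taken to expose the Cα-Re face of 2-bromoacrolein, as established for simple dienes. Adduct 7 needs attack on the Cα-Si face, so the catalyst from N-tosyl-D-tryptophan and BuB(OH)2 is specified; were the sense reversed for this diene, the L-catalyst would be used and nothing else would change.

**Step 1**
Reactants: 1 furfuryl alcohol; 2 benzoyl chloride
Product: 3 furfuryl benzoate (furan-2-ylmethyl benzoate)
Conditions: Et3N, DMAP (cat.), CH2Cl2, 0 °C
Reagents that add atoms: none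
Why: Base-mediated O-acylation (nucleophilic acyl substitution) of a primary alcohol, with amine present throughout so that the acid-sensitive furfuryl system never meets HCl.

**Step 2**
Reactants: 4 acrolein
Product: 6 2-bromoacrolein, via 2,3-dibromopropanal 5 (not isolated)
Conditions: Br2, CH2Cl2, −78 to 0 °C; then Et3N, 0 °C; distilled at reduced pressure and used fresh
Reagents that add atoms: bromine, BrBr
Why: Electrophilic addition of bromine to the alkene followed by E1cB-type loss of HBr from the acidic α-position gives the α-bromo enal, which is used at once because it polymerises.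

**Step 3**
Reactants: 3 furfuryl benzoate; 6 2-bromoacrolein
Product: 7 [(1R,2S,4S)-2-bromo-2-formyl-7-oxabicyclo[2.2.1]hept-5-en-1-yl]methyl benzoate (formyl exo and bromine endo)
Conditions: (4R)-2-butyl-4-(1H-indol-3-ylmethyl)-3-tosyl-1,3,2-oxazaborolidin-5-one (10 mol%), 3 (2 equiv), CH2Cl2, −78 °C; quenched cold, product used at once
Reagents that add atoms: none
Why: The boron atom binds the formyl oxygen of s-cis 2-bromoacrolein and the indole ring covers one face of the enal, so the furan adds to the open Cα-Si face in a concerted but asynchronous [4+2] cycloaddition; the closest known reaction is the addition of furan itself to 2-bromoacrolein under the same type of oxazaborolidinone. The six-membered carbocycle C1–C6 closes in this single intermolecular suprafacial cycloaddition by forming C1–C2 and C3–C4 together, the furan oxygen becoming the C1–O–C4 bridge. C1 and C4 are set by the catalyst-controlled enantioface of the dienophile combined with the exo-formyl topology, and C2 (formyl exo, bromine endo) by the intrinsic preference of α-bromoacrolein for an exo aldehyde. The step needs ortho regiochemistry, which the diene secures because its unsubstituted α-carbon (C4) carries the larger HOMO coefficient and bonds to the electrophilic methylene (C3), leaving the bromine-bearing carbon to bond to C1. It also needs kinetic control, which the low temperature should secure against cycloreversion and against Friedel–Crafts-type conjugate addition at the free furan position.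

**Step 4**
Reactants: 7
Product: 8 [(1S,2S,4S,5R,6S)-2-bromo-2-formyl-5,6-dihydroxy-7-oxabicyclo[2.2.1]heptan-1-yl]methyl benzoate (5,6-exo,exo-diol)
Conditions: OsO4 (2 mol%), NMO, acetone/H2O, 0 °C
Reagents that add atoms: osmium tetroxide, O=[Os](=O)(=O)=O (delivers both oxygens, catalytic); N-methylmorpholine N-oxide, C[N+]1([O-])CCOCC1 and water, O (net oxygen sources)
Why: Catalytic osmium tetroxide dihydroxylation by concerted [3+2] addition occurs on the exo face of the strained alkene, the endo face being screened by the C2 bromine and the C2–C3 bridge, which places both new oxygens at C5 and C6 cis to the bridge oxygen and also removes the alkene needed for cycloreversion.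

**Step 5**
Reactants: 8
Product: 9 [(1S,2S,4S,5S,6S)-2-bromo-2-formyl-5,6-(isopropylidenedioxy)-7-oxabicyclo[2.2.1]heptan-1-yl]methyl benzoate
Conditions: 2,2-dimethoxypropane, PPTS (cat.), acetone, rt
Reagents that add atoms: 2,2-dimethoxypropane, COC(C)(C)OC
Why: Acid-catalysed acetal exchange (acetonide formation) is fast on a rigid cis-exo diol, while the neopentyl α-bromo aldehyde, whose oxocarbenium ion is destabilised by bromine, should not be acetalised.

**Step 6**
Reactants: 9
Product: 10 (1S,2S,4S,5S,6S)-1-(benzoyloxymethyl)-2-bromo-5,6-(isopropylidenedioxy)-7-oxabicyclo[2.2.1]heptane-2-carboxylic acid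
Conditions: NaClO2, NaH2PO4, 2-methyl-2-butene, t-BuOH/H2O, 0 °C to rt
Reagents that add atoms: sodium chlorite, [Na+].[O-]Cl=O
Why: Pinnick oxidation converts the non-enolisable aldehyde to the acid under buffered conditions that leave the acetonide, the benzoate and the tertiary bromide alone, with 2-methyl-2-butene taking up the hypochlorous acid.

**Step 7**
Reactants: 10
Product: 13 [(1S,4S,5S,6S)-5,6-(isopropylidenedioxy)-2-oxo-7-oxabicyclo[2.2.1]heptan-1-yl]methyl benzoate, via acyl azide 11 (not isolated), via isocyanate 12 (not isolated)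
Conditions: DPPA, Et3N, toluene, rt then 80 °C; then THF/H2O/AcOH, 40 °C
Reagents that add atoms: water, O (the C2 carbonyl oxygen); diphenylphosphoryl azide, [N-]=[N+]=NP(=O)(Oc1ccccc1)Oc1ccccc1 (azide nitrogen of 11 and 12 only)
Why: Curtius rearrangement of the acyl azide (C2 migrates with retention) gives an α-bromo isocyanate whose hydrolysis passes through a geminal bromo amine that expels bromide to an iminium ion and ends at the ketone, the established unmasking of α-halo acid ketene equivalents, run here without hydroxide so that the C7 benzoate survives.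

**Step 8**
Reactants: 13
Product: 16 [(1S,5S,6S)-1-hydroxy-5,6-(isopropylidenedioxy)-2-oxocyclohex-3-en-1-yl]methyl benzoate, via silyl enol ether 14 (not isolated), via silyl ether 15 (not isolated)
Conditions: TMSOTf, Et3N, CH2Cl2, 0 °C to rt; then aq. citric acid, THF, rt
Reagents that add atoms: trimethylsilyl trifluoromethanesulfonate, C[Si](C)(C)OS(=O)(=O)C(F)(F)F (silyl group of 14 and 15 only; 16 is an isomer of 13)
Why: Soft enolisation gives the C2=C3 silyl enol ether and silyl-triflate-assisted E1cB-type β-elimination then breaks the C4–O bond, as known for 7-oxabicyclo[2.2.1]heptan-2-ones, so that C3=C4 forms and the bridge oxygen stays on C1 as a silyl ether (no free alkoxide to attract the C7 benzoyl group) until mild acid removes it; C1 being quaternary, no aromatisation can follow and no stereocentre is touched.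

**Step 9**
Reactants: 16
Product: 17 [(1R,2S,5S,6S)-1,2-dihydroxy-5,6-(isopropylidenedioxy)cyclohex-3-en-1-yl]methyl benzoate
Conditions: Me4NBH(OAc)3, MeCN/AcOH, −30 to 0 °C
Reagents that add atoms: none
Why: Evans–Saksena hydroxyl-directed reduction, in which the C1 hydroxyl displaces acetate on boron and the resulting alkoxyborohydride delivers hydride intramolecularly to the carbonyl carbon on the face of the C1–O bond, should give 1,2-reduction of the enone and a C2 hydroxyl trans to the C1 hydroxyl.

**Step 10**
Reactants: 17; 2 benzoyl chloride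
Product: 18 [(1R,2S,5S,6S)-2-(benzoyloxy)-1-hydroxy-5,6-(isopropylidenedioxy)cyclohex-3-en-1-yl]methyl benzoate
Conditions: pyridine, DMAP (cat.), CH2Cl2, 0 °C
Reagents that add atoms: none
Why: DMAP-catalysed O-acylation should occur at the secondary allylic C2 hydroxyl only, since the tertiary C1 hydroxyl is inert under these conditions and the C5 and C6 oxygens are masked.

**Step 11**
Reactants: 18
Product: 19 [(1S,2S,5S,6S)-2-(benzoyloxy)-1,5,6-trihydroxycyclohex-3-en-1-yl]methyl benzoate
Conditions: AcOH/H2O (4:1), 45 °C
Reagents that add atoms: none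
Why: Acid-catalysed acetal hydrolysis frees the C5/C6 cis-diol under conditions too mild to hydrolyse or shift the benzoates.

**Step 12**
Reactants: 19; 2 benzoyl chloride
Product: 20 [(1S,2S,5S,6S)-2,5-bis(benzoyloxy)-1,6-dihydroxycyclohex-3-en-1-yl]methyl benzoate (target, CNP0128482.4)
Conditions: 2 (1.05 equiv), pyridine, CH2Cl2, −40 to −20 °C
Reagents that add atoms: none
Why: Kinetically controlled regioselective O-acylation should give the C5 benzoate, because the C5 hydroxyl is allylic and flanked by the flat sp2 carbon C4, the C6 hydroxyl is crowded by the fully substituted C1, and the tertiary C1 hydroxyl does not react.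

**Compound list**
1 | furfuryl alcohol | OCc1ccco1 | starting material
2 | benzoyl chloride | O=C(Cl)c1ccccc1 | starting material
3 | furfuryl benzoate | O=C(OCc1ccco1)c1ccccc1 | intermediate
4 | acrolein | C=CC=O | starting material
5 | 2,3-dibromopropanal (racemic) | O=CC(Br)CBr | intermediate (not isolated)
6 | 2-bromoacrolein | C=C(Br)C=O | intermediate
7 | [(1R,2S,4S)-2-bromo-2-formyl-7-oxabicyclo[2.2.1]hept-5-en-1-yl]methyl benzoate, formyl exo | O=C(OC[C@]12O[C@H](C=C1)C[C@@]2(Br)C=O)c1ccccc1 | intermediate
8 | [(1S,2S,4S,5R,6S)-2-bromo-2-formyl-5,6-dihydroxy-7-oxabicyclo[2.2.1]heptan-1-yl]methyl benzoate, exo,exo-diol | O=C(OC[C@]12O[C@@H](C[C@@]2(Br)C=O)[C@H](O)[C@@H]1O)c1ccccc1 | intermediate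
9 | [(1S,2S,4S,5S,6S)-2-bromo-2-formyl-5,6-(isopropylidenedioxy)-7-oxabicyclo[2.2.1]heptan-1-yl]methyl benzoate | O=C(OC[C@]12O[C@@H](C[C@@]2(Br)C=O)[C@@H]2OC(C)(C)O[C@H]12)c1ccccc1 | intermediate
10 | (1S,2S,4S,5S,6S)-1-(benzoyloxymethyl)-2-bromo-5,6-(isopropylidenedioxy)-7-oxabicyclo[2.2.1]heptane-2-carboxylic acid | O=C(OC[C@]12O[C@@H](C[C@@]2(Br)C(=O)O)[C@@H]2OC(C)(C)O[C@H]12)c1ccccc1 | intermediate
11 | acyl azide of 10 | O=C(OC[C@]12O[C@@H](C[C@@]2(Br)C(=O)N=[N+]=[N-])[C@@H]2OC(C)(C)O[C@H]12)c1ccccc1 | intermediate (not isolated)
12 | [(1S,2S,4S,5S,6S)-2-bromo-2-isocyanato-5,6-(isopropylidenedioxy)-7-oxabicyclo[2.2.1]heptan-1-yl]methyl benzoate | O=C(OC[C@]12O[C@@H](C[C@@]2(Br)N=C=O)[C@@H]2OC(C)(C)O[C@H]12)c1ccccc1 | intermediate (not isolated)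
13 | [(1S,4S,5S,6S)-5,6-(isopropylidenedioxy)-2-oxo-7-oxabicyclo[2.2.1]heptan-1-yl]methyl benzoate | O=C(OC[C@]12O[C@@H](CC2=O)[C@@H]2OC(C)(C)O[C@H]12)c1ccccc1 | intermediate
14 | [(1S,4S,5S,6S)-5,6-(isopropylidenedioxy)-2-(trimethylsilyloxy)-7-oxabicyclo[2.2.1]hept-2-en-1-yl]methyl benzoate | O=C(OC[C@]12O[C@@H](C=C2O[Si](C)(C)C)[C@@H]2OC(C)(C)O[C@H]12)c1ccccc1 | intermediate (not isolated)
15 | [(1S,5S,6S)-5,6-(isopropylidenedioxy)-2-oxo-1-(trimethylsilyloxy)cyclohex-3-en-1-yl]methyl benzoate | O=C(OC[C@@]1(O[Si](C)(C)C)C(=O)C=C[C@@H]2OC(C)(C)O[C@H]12)c1ccccc1 | intermediate (not isolated)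
16 | [(1S,5S,6S)-1-hydroxy-5,6-(isopropylidenedioxy)-2-oxocyclohex-3-en-1-yl]methyl benzoate | O=C(OC[C@@]1(O)C(=O)C=C[C@@H]2OC(C)(C)O[C@H]12)c1ccccc1 | intermediate
17 | [(1R,2S,5S,6S)-1,2-dihydroxy-5,6-(isopropylidenedioxy)cyclohex-3-en-1-yl]methyl benzoate | O=C(OC[C@@]1(O)[C@@H](O)C=C[C@@H]2OC(C)(C)O[C@H]12)c1ccccc1 | intermediate
18 | [(1R,2S,5S,6S)-2-(benzoyloxy)-1-hydroxy-5,6-(isopropylidenedioxy)cyclohex-3-en-1-yl]methyl benzoate | O=C(OC[C@@]1(O)[C@@H](OC(=O)c2ccccc2)C=C[C@@H]2OC(C)(C)O[C@H]12)c1ccccc1 | intermediate
19 | [(1S,2S,5S,6S)-2-(benzoyloxy)-1,5,6-trihydroxycyclohex-3-en-1-yl]methyl benzoate | O=C(OC[C@@]1(O)[C@@H](OC(=O)c2ccccc2)C=C[C@H](O)[C@@H]1O)c1ccccc1 | intermediate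
20 | [(1S,2S,5S,6S)-2,5-bis(benzoyloxy)-1,6-dihydroxycyclohex-3-en-1-yl]methyl benzoate | O=C(OC[C@@]1(O)[C@@H](OC(=O)c2ccccc2)C=C[C@H](OC(=O)c2ccccc2)[C@@H]1O)c1ccccc1 | target

**Step count**
Total: 12 steps. Longest linear sequence: 11 steps (steps 1 and 3–12 from furfuryl alcohol; step 2 is a one-step side branch).

**Steps most likely to fail**

Step 3. The ester-bearing furan is a weaker diene than furan. The cycloaddition may be overtaken by Friedel–Crafts-type conjugate addition at the free α-position, reversed on warming, or lose enantioface control through a pathway not bound to the catalyst. The fallback gives up catalyst control and resolves instead. It sets out from 3 and 6: ZnI2-promoted cycloaddition (CH2Cl2, 0 °C) should give 7 together with the enantiomer of 7 F1, with the same ortho and exo-formyl preferences. The racemate is taken through the conditions of steps 4 to 6, which give, beside 8, 9 and 10, the mirror-image diol F2, the mirror-image acetonide aldehyde F3 and the mirror-image acid F4. The racemic acid is then crystallised with half an equivalent of 1-phenylethylamine (the enantiomer that gives the less soluble diastereomeric salt with 10); the 1-phenylethylammonium salt of 10 F5 is collected and acidified. The fallback rejoins the route at 10.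

Step 12. Discrimination between the C5 and C6 hydroxyls may be poor, leading to acylation at C6, double acylation or base-mediated benzoyl migration. The fallback replaces direct acylation by stereoelectronically controlled opening of a cyclic orthoester. It sets out from 19: trimethyl orthobenzoate and CSA in CH2Cl2 should give the cyclic orthobenzoate F6 across O5 and O6, the only secondary cis-diol. Aqueous acetic acid then opens it by the axial-ester rule for orthoester hydrolysis. With the C7 group equatorial, O6 is equatorial and the allylic O5 pseudoaxial, so the benzoyl group should end on O5. This gives 20 directly.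

Step 9. If hydride delivery through the tertiary C1 alkoxyborohydride is slow, facial control may be lost or conjugate reduction may compete. The fallback uses external hydride and corrects the configuration afterwards. It sets out from 16: Luche reduction (NaBH4, CeCl3·7H2O, MeOH, −78 °C) is 1,2-selective for enones. Any trans-diol formed is 17 itself. The C2-epimeric cis-diol F7 that may accompany or replace it is treated with benzoic acid, PPh3 and diisopropyl azodicarboxylate; this Mitsunobu esterification inverts C2 and installs the benzoate in one operation. The fallback rejoins the route at 18.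

**Further compounds**
F1 | step 3 | [(1S,2R,4R)-2-bromo-2-formyl-7-oxabicyclo[2.2.1]hept-5-en-1-yl]methyl benzoate (enantiomer of 7) | O=C(OC[C@@]12O[C@@H](C=C1)C[C@]2(Br)C=O)c1ccccc1
F2 | step 3 | [(1R,2R,4R,5S,6R)-2-bromo-2-formyl-5,6-dihydroxy-7-oxabicyclo[2.2.1]heptan-1-yl]methyl benzoate (enantiomer of 8) | O=C(OC[C@@]12O[C@H](C[C@]2(Br)C=O)[C@@H](O)[C@H]1O)c1ccccc1
F3 | step 3 | [(1R,2R,4R,5R,6R)-2-bromo-2-formyl-5,6-(isopropylidenedioxy)-7-oxabicyclo[2.2.1]heptan-1-yl]methyl benzoate (enantiomer of 9) | O=C(OC[C@@]12O[C@H](C[C@]2(Br)C=O)[C@H]2OC(C)(C)O[C@@H]12)c1ccccc1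
F4 | step 3 | (1R,2R,4R,5R,6R)-1-(benzoyloxymethyl)-2-bromo-5,6-(isopropylidenedioxy)-7-oxabicyclo[2.2.1]heptane-2-carboxylic acid (enantiomer of 10) | O=C(OC[C@@]12O[C@H](C[C@]2(Br)C(=O)O)[C@H]2OC(C)(C)O[C@@H]12)c1ccccc1
F5 | step 3 | 1-phenylethylammonium salt of 10 (hand of the amine not drawn) | O=C(OC[C@]12O[C@@H](C[C@@]2(Br)C(=O)[O-])[C@@H]2OC(C)(C)O[C@H]12)c1ccccc1.CC([NH3+])c1ccccc1
F6 | step 12 | cyclic orthobenzoate (2-methoxy-2-phenyl-1,3-dioxolane across O5 and O6) of 19, mixture at the orthoester carbon | O=C(OC[C@@]1(O)[C@@H](OC(=O)c2ccccc2)C=C[C@@H]2OC(OC)(c3ccccc3)O[C@H]12)c1ccccc1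
F7 | step 9 | [(1R,2R,5S,6S)-1,2-dihydroxy-5,6-(isopropylidenedioxy)cyclohex-3-en-1-yl]methyl benzoate (C2 epimer of 17) | O=C(OC[C@@]1(O)[C@H](O)C=C[C@@H]2OC(C)(C)O[C@H]12)c1ccccc1
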